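**Strategy**

Ring B is built, not bought. The disconnection cuts its C1–C6 and C2–C3 bonds (C1 = bridge carbon, C3 = aryloxy carbon, C4 = hydroxyl carbon), so that a Diels–Alder benzannulation joins a ring A benzyl ethynyl ketone to a 4-aryloxy-1-methoxy-3-silyloxybutadiene carrying rings C and D. The step exploits that ring B bears its OH para to the bridge carbon and the ring C oxygen ortho to that OH, the pattern such a diene imprints on an acyl alkyne; loss of methanol and silyl aromatizes without an oxidant. The precursor is the (1E,3Z) silyl dienol ether of a 1-aryloxy-4-methoxybutenone, with the ring D phenol masked as a triisopropylsilyl ether.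

Key step: step 10

Remark: the ring D oxygen is carried as a triisopropylsilyl ether and the oxyacetic acid arm is released by hydrogenolysis of a benzyl ester, so that no aryl silyl ether meets hydroxide; the transient species 5, 18 and 21 are racemic, their stereocenters vanish within the same step, and the target has none.

**Route**

Step 1
Reactants: 1 (2-bromo-5-methoxyphenyl)acetic acid
Product: 3 2-(2-bromo-5-methoxyphenyl)-N-methoxy-N-methylacetamide, via acyl imidazolide 2 (not isolated)
Conditions: CDI, CH2Cl2, rt; then MeNHOMe·HCl, rt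
Reagents that add atoms: N,O-dimethylhydroxylamine hydrochloride, CNOC.Cl; 1,1'-carbonyldiimidazole, O=C(n1ccnc1)n1ccnc1 (supplies only the imidazolyl group of intermediate 2)
Why: Amide coupling through an activated acyl azole: the acid is converted into acyl imidazolide 2, which the hydroxylamine aminolyzes, while the aryl bromide and methyl ether are inert.

Step 2
Reactants: 3 2-(2-bromo-5-methoxyphenyl)-N-methoxy-N-methylacetamide; 4 ethynylmagnesium bromide
Product: 6 1-(2-bromo-5-methoxyphenyl)but-3-yn-2-one, via magnesium hemiaminal chelate 5 (not isolated)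
Conditions: HC≡CMgBr (2.5 equiv), THF, 0 °C; inverse quench into cold 1 M HCl
Reagents that add atoms: none
Why: Weinreb ketone synthesis: the alkynyl Grignard reagent adds once to give the stable five-membered chelate 5, which collapses to the ynone only in the acidic quench, where the released amine is protonated and cannot add to the ynone.

Step 3
Reactants: 7 3-hydroxybenzaldehyde
Product: 8 3-[(triisopropylsilyl)oxy]benzaldehyde
Conditions: TIPSCl, imidazole, DMF, rt
Reagents that add atoms: chlorotriisopropylsilane, CC(C)[Si](Cl)(C(C)C)C(C)C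
Why: Imidazole-promoted O-silylation of a phenol; the bulky silyl ether is chosen to resist the amide base, acid chloride, trifluoroacetic acid and carbonate steps ahead.

Step 4
Reactants: 9 4-(hydroxymethyl)phenol; 10 benzyl bromoacetate
Product: 11 benzyl [4-(hydroxymethyl)phenoxy]acetate
Conditions: K2CO3, acetone, 50 °C
Reagents that add atoms: none
Why: Williamson ether synthesis in which carbonate deprotonates only the phenol, far more acidic than the benzylic alcohol, and the phenoxide displaces bromide from the reactive alpha-bromo ester.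

Step 5
Reactants: 11 benzyl [4-(hydroxymethyl)phenoxy]acetate
Product: 12 {4-[2-(benzyloxy)-2-oxoethoxy]benzyl}triphenylphosphonium bromide
Conditions: PPh3·HBr, MeCN, 80 °C
Reagents that add atoms: triphenylphosphine hydrobromide, Br.c1ccc(cc1)P(c1ccccc1)c1ccccc1
Why: Phosphonium salt formation by acid-mediated substitution: HBr ionizes the para-alkoxybenzylic alcohol to a stabilized benzylic cation or bromide that triphenylphosphine captures, and the benzyl ester tolerates the anhydrous acid.

Step 6
Reactants: 12 {4-[2-(benzyloxy)-2-oxoethoxy]benzyl}triphenylphosphonium bromide; 8 3-[(triisopropylsilyl)oxy]benzaldehyde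
Product: 14 benzyl [4-(2-{3-[(triisopropylsilyl)oxy]phenyl}ethenyl)phenoxy]acetate (expected as an E/Z mixture), via phosphonium ylide 13 (not isolated)
Conditions: LiN(SiMe3)2 (1.0 equiv), THF, −78 °C; then 8, −78 °C to rt
Reagents that add atoms: none
Why: Wittig olefination of a non-enolizable aldehyde with a semi-stabilized benzylic ylide, made with one equivalent of a non-nucleophilic base because the phosphonium CH2 is far more acidic than the ester alpha-CH2; the alkene geometry is irrelevant since the double bond is hydrogenated next.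

Step 7
Reactants: 14 benzyl [4-(2-{3-[(triisopropylsilyl)oxy]phenyl}ethenyl)phenoxy]acetate
Product: 15 [4-(2-{3-[(triisopropylsilyl)oxy]phenyl}ethyl)phenoxy]acetic acid
Conditions: H2 (1 atm), 10% Pd/C, EtOAc, rt
Reagents that add atoms: none
Why: Heterogeneous catalytic hydrogenation saturates the stilbene and hydrogenolyzes the benzyl ester in one neutral operation, leaving the aryl silyl ether and the aryl–O–CH2 bond untouched.

Step 8
Reactants: 15 [4-(2-{3-[(triisopropylsilyl)oxy]phenyl}ethyl)phenoxy]acetic acid; 16 methyl vinyl ether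
Product: 19 (E)-4-methoxy-1-[4-(2-{3-[(triisopropylsilyl)oxy]phenyl}ethyl)phenoxy]but-3-en-2-one, via acid chloride 17 (not isolated), via chloro ether ketone 18 (not isolated)
Conditions: (COCl)2, DMF (cat.), CH2Cl2, 0 °C to rt, evaporate; methyl vinyl ether (excess), CH2Cl2, 0 °C to rt, sealed; then Et3N, 0 °C
Reagents that add atoms: oxalyl chloride, ClC(=O)C(=O)Cl (supplies only the chlorine of intermediates 17 and 18; none of its atoms remains in 19)
Why: Acylation of an enol ether by an inductively activated alpha-aryloxy acid chloride gives adduct 18, and E1cB loss of HCl on adding triethylamine gives the conjugated (E)-beta-methoxy enone; the amine is withheld until the acid chloride is consumed so that no ketene can form.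

Step 9
Reactants: 19 (E)-4-methoxy-1-[4-(2-{3-[(triisopropylsilyl)oxy]phenyl}ethyl)phenoxy]but-3-en-2-one
Product: 20 (1E,3Z)-1-methoxy-3-[(trimethylsilyl)oxy]-4-[4-(2-{3-[(triisopropylsilyl)oxy]phenyl}ethyl)phenoxy]buta-1,3-diene
Conditions: TMSOTf, Et3N, Et2O, 0 °C; used crude after filtration
Reagents that add atoms: trimethylsilyl trifluoromethanesulfonate, C[Si](C)(C)OS(=O)(=O)C(F)(F)F
Why: Silyl enol ether formation by soft enolization at the only enolizable position, the aryloxy-substituted CH2; the (3Z) geometry is expected because it keeps the aryloxy group away from the vinyl substituent (least allylic 1,3-strain), which places both terminal oxygens on the outside of the s-cis diene.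

Step 10
Reactants: 20 (1E,3Z)-1-methoxy-3-[(trimethylsilyl)oxy]-4-[4-(2-{3-[(triisopropylsilyl)oxy]phenyl}ethyl)phenoxy]buta-1,3-diene; 6 1-(2-bromo-5-methoxyphenyl)but-3-yn-2-one
Product: 22 2-(2-bromo-5-methoxyphenyl)-1-{4-hydroxy-3-[4-(2-{3-[(triisopropylsilyl)oxy]phenyl}ethyl)phenoxy]phenyl}ethan-1-one, via cis cycloadduct 21 (not isolated)
Conditions: 6 (1.3 equiv), toluene, 80 °C; then 1 M HCl, THF, 0 °C to rt
Reagents that add atoms: none
Why: The electron-rich diene 20 and the electron-poor ynone 6 should combine in a normal-demand, concerted but asynchronous intermolecular [4+2] cycloaddition that closes ring B as cyclohexa-1,4-diene 21: the aryloxy-bearing diene terminus, enriched by the 3-silyloxy group and vinylogously by the 1-methoxy group, bonds to the unsubstituted alkyne carbon (ring B C2–C3), and the methoxy-bearing terminus bonds to the acyl-bearing carbon (ring B C1–C6). The closest known reaction type is the phenol synthesis from 1-methoxy-3-silyloxybutadienes and acetylenic ketones or esters, and 4-oxygenated dienes of this family are established cycloaddition partners. On acidification the methoxy group of 21, a vinylogous mixed acetal oxygen through the silyl enol ether, ionizes (or is beta-eliminated after enol ether hydrolysis), and tautomerization delivers the phenol with no oxidant. The two sp3 centers of 21 are transient, so no stereocontrol is needed and 22 has no stereocenter. The step needs regioselectivity (acyl para to OH, aryloxy ortho to OH), secured by the matched push of the two oxygen donors and the pull of the ynone carbonyl, and chemoselective loss of methanol instead of the aryloxide, secured because the aryloxy group sits alpha and not beta to the emerging carbonyl carbon and is not activated for ionization.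

Step 11
Reactants: 22 2-(2-bromo-5-methoxyphenyl)-1-{4-hydroxy-3-[4-(2-{3-[(triisopropylsilyl)oxy]phenyl}ethyl)phenoxy]phenyl}ethan-1-one
Product: 23 4-[2-(2-bromo-5-methoxyphenyl)ethyl]-2-[4-(2-{3-[(triisopropylsilyl)oxy]phenyl}ethyl)phenoxy]phenol
Conditions: Et3SiH (4 equiv), TFA, CH2Cl2, 0 °C to rt
Reagents that add atoms: none
Why: Ionic hydrogenation: protonation of the electron-rich para-hydroxyaryl ketone and two hydride transfers from the silane through a benzylic cation reduce C=O to CH2, while the aryl bromide, diaryl ether and acid-resistant aryl silyl ether persist.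

Step 12
Reactants: 23 4-[2-(2-bromo-5-methoxyphenyl)ethyl]-2-[4-(2-{3-[(triisopropylsilyl)oxy]phenyl}ethyl)phenoxy]phenol
Product: 24 1-bromo-4-methoxy-2-(2-{4-methoxy-3-[4-(2-{3-[(triisopropylsilyl)oxy]phenyl}ethyl)phenoxy]phenyl}ethyl)benzene
Conditions: MeI, K2CO3, acetone, rt
Reagents that add atoms: iodomethane, CI
Why: Williamson O-methylation of the only free phenol; the ring D oxygen is still silylated and, with the ketone gone, no acidic C–H competes.

Step 13
Reactants: 24 1-bromo-4-methoxy-2-(2-{4-methoxy-3-[4-(2-{3-[(triisopropylsilyl)oxy]phenyl}ethyl)phenoxy]phenyl}ethyl)benzene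
Product: 25 3-[2-(4-{5-[2-(2-bromo-5-methoxyphenyl)ethyl]-2-methoxyphenoxy}phenyl)ethyl]phenol
Conditions: TBAF, THF, 0 °C; AcOH quench
Reagents that add atoms: none
Why: Fluoride-induced desilylation driven by the strong Si–F bond frees the ring D phenol selectively; methyl ethers and the aryl bromide are inert.

Step 14
Reactants: 25 3-[2-(4-{5-[2-(2-bromo-5-methoxyphenyl)ethyl]-2-methoxyphenoxy}phenyl)ethyl]phenol
Product: 26 di-O-methyl dihydroptychantol A (18-membered macrocyclic bis(bibenzyl) with methoxy groups on rings A and B)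
Conditions: CuI (0.5 equiv), N,N-dimethylglycine, Cs2CO3, 1,4-dioxane, 100 °C, 0.003 M, slow addition
Reagents that add atoms: none
Why: Intramolecular Ullmann diaryl ether synthesis: the copper phenoxide of ring D couples with the ring A bromide, high dilution favors closure of the 18-membered ring over oligomerization, and the ring B oxygen is blocked as its methyl ether.

Step 15
Reactants: 26 di-O-methyl dihydroptychantol A
Product: 28 dihydroptychantol A, via bis(dibromoboryl) aryl ether 27 (not isolated)
Conditions: BBr3, CH2Cl2, −78 °C to rt; then H2O, 0 °C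
Reagents that add atoms: boron tribromide, BrB(Br)Br (supplies only the dibromoboryl groups of intermediate 27)
Why: Lewis acid ether cleavage: BBr3 coordinates each methoxy oxygen and bromide attacks the methyl group in an SN2 step to give aryl borate 27, which hydrolyzes on work-up; the diaryl ether links have no sp3 carbon and survive.

**Compound list**

1 | (2-bromo-5-methoxyphenyl)acetic acid | COc1ccc(Br)c(CC(=O)O)c1 | starting material
2 | 1-[(2-bromo-5-methoxyphenyl)acetyl]-1H-imidazole | COc1ccc(Br)c(CC(=O)n2ccnc2)c1 | intermediate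
3 | 2-(2-bromo-5-methoxyphenyl)-N-methoxy-N-methylacetamide | COc1ccc(Br)c(CC(=O)N(C)OC)c1 | intermediate
4 | ethynylmagnesium bromide | C#C[Mg]Br | starting material
5 | bromomagnesium 1-(2-bromo-5-methoxyphenyl)-2-[methoxy(methyl)amino]but-3-yn-2-olate (racemic chelate) | COc1ccc(Br)c(CC(O[Mg]Br)(C#C)N(C)OC)c1 | intermediate
6 | 1-(2-bromo-5-methoxyphenyl)but-3-yn-2-one | C#CC(=O)Cc1cc(OC)ccc1Br | intermediate
7 | 3-hydroxybenzaldehyde | O=Cc1cccc(O)c1 | starting material
8 | 3-[(triisopropylsilyl)oxy]benzaldehyde | O=Cc1cccc(O[Si](C(C)C)(C(C)C)C(C)C)c1 | intermediate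
9 | 4-(hydroxymethyl)phenol | OCc1ccc(O)cc1 | starting material
10 | benzyl bromoacetate | BrCC(=O)OCc1ccccc1 | starting material
11 | benzyl [4-(hydroxymethyl)phenoxy]acetate | OCc1ccc(OCC(=O)OCc2ccccc2)cc1 | intermediate
12 | {4-[2-(benzyloxy)-2-oxoethoxy]benzyl}triphenylphosphonium bromide | [Br-].O=C(COc1ccc(C[P+](c2ccccc2)(c2ccccc2)c2ccccc2)cc1)OCc1ccccc1 | intermediate
13 | benzyl {4-[(triphenyl-lambda5-phosphanylidene)methyl]phenoxy}acetate (ylide) | O=C(COc1ccc(C=P(c2ccccc2)(c2ccccc2)c2ccccc2)cc1)OCc1ccccc1 | intermediate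
14 | benzyl [4-(2-{3-[(triisopropylsilyl)oxy]phenyl}ethenyl)phenoxy]acetate (E/Z mixture, geometry not controlled) | O=C(COc1ccc(C=Cc2cccc(O[Si](C(C)C)(C(C)C)C(C)C)c2)cc1)OCc1ccccc1 | intermediate
15 | [4-(2-{3-[(triisopropylsilyl)oxy]phenyl}ethyl)phenoxy]acetic acid | OC(=O)COc1ccc(CCc2cccc(O[Si](C(C)C)(C(C)C)C(C)C)c2)cc1 | intermediate
16 | methyl vinyl ether (methoxyethene) | COC=C | starting material
17 | [4-(2-{3-[(triisopropylsilyl)oxy]phenyl}ethyl)phenoxy]acetyl chloride | ClC(=O)COc1ccc(CCc2cccc(O[Si](C(C)C)(C(C)C)C(C)C)c2)cc1 | intermediate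
18 | 4-chloro-4-methoxy-1-[4-(2-{3-[(triisopropylsilyl)oxy]phenyl}ethyl)phenoxy]butan-2-one (racemic) | COC(Cl)CC(=O)COc1ccc(CCc2cccc(O[Si](C(C)C)(C(C)C)C(C)C)c2)cc1 | intermediate
19 | (E)-4-methoxy-1-[4-(2-{3-[(triisopropylsilyl)oxy]phenyl}ethyl)phenoxy]but-3-en-2-one | CO/C=C/C(=O)COc1ccc(CCc2cccc(O[Si](C(C)C)(C(C)C)C(C)C)c2)cc1 | intermediate
20 | (1E,3Z)-1-methoxy-3-[(trimethylsilyl)oxy]-4-[4-(2-{3-[(triisopropylsilyl)oxy]phenyl}ethyl)phenoxy]buta-1,3-diene | CO/C=C/C(O[Si](C)(C)C)=C/Oc1ccc(CCc2cccc(O[Si](C(C)C)(C(C)C)C(C)C)c2)cc1 | intermediate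
21 | 2-(2-bromo-5-methoxyphenyl)-1-{cis-6-methoxy-3-[4-(2-{3-[(triisopropylsilyl)oxy]phenyl}ethyl)phenoxy]-4-[(trimethylsilyl)oxy]cyclohexa-1,4-dien-1-yl}ethan-1-one (racemic, one enantiomer drawn) | CO[C@H]1C=C(O[Si](C)(C)C)[C@@H](Oc2ccc(CCc3cccc(O[Si](C(C)C)(C(C)C)C(C)C)c3)cc2)C=C1C(=O)Cc1cc(OC)ccc1Br | intermediate
22 | 2-(2-bromo-5-methoxyphenyl)-1-{4-hydroxy-3-[4-(2-{3-[(triisopropylsilyl)oxy]phenyl}ethyl)phenoxy]phenyl}ethan-1-one | COc1ccc(Br)c(CC(=O)c2ccc(O)c(Oc3ccc(CCc4cccc(O[Si](C(C)C)(C(C)C)C(C)C)c4)cc3)c2)c1 | intermediate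
23 | 4-[2-(2-bromo-5-methoxyphenyl)ethyl]-2-[4-(2-{3-[(triisopropylsilyl)oxy]phenyl}ethyl)phenoxy]phenol | COc1ccc(Br)c(CCc2ccc(O)c(Oc3ccc(CCc4cccc(O[Si](C(C)C)(C(C)C)C(C)C)c4)cc3)c2)c1 | intermediate
24 | 1-bromo-4-methoxy-2-(2-{4-methoxy-3-[4-(2-{3-[(triisopropylsilyl)oxy]phenyl}ethyl)phenoxy]phenyl}ethyl)benzene | COc1ccc(Br)c(CCc2ccc(OC)c(Oc3ccc(CCc4cccc(O[Si](C(C)C)(C(C)C)C(C)C)c4)cc3)c2)c1 | intermediate
25 | 3-[2-(4-{5-[2-(2-bromo-5-methoxyphenyl)ethyl]-2-methoxyphenoxy}phenyl)ethyl]phenol | COc1ccc(Br)c(CCc2ccc(OC)c(Oc3ccc(CCc4cccc(O)c4)cc3)c2)c1 | intermediate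
26 | di-O-methyl dihydroptychantol A (ring A and ring B methyl ethers of the macrocycle) | COc1ccc2c(c1)CCc1ccc(OC)c(c1)Oc1ccc(cc1)CCc1cccc(c1)O2 | intermediate
27 | bis(dibromoboryl) ether of dihydroptychantol A | BrB(Br)Oc1ccc2c(c1)CCc1ccc(OB(Br)Br)c(c1)Oc1ccc(cc1)CCc1cccc(c1)O2 | intermediate
28 | dihydroptychantol A | Oc1ccc2c(c1)CCc1ccc(O)c(c1)Oc1ccc(cc1)CCc1cccc(c1)O2 | target

**Step count and risks**

Total step count: 15. Longest linear sequence: 12 steps (steps 4 to 15, from 9 to 28).

Steps most likely to fail: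

1. Step 10 (key benzannulation). The enolizable terminal ynone may oligomerize or enolize on heating, or the silyl dienol ether may hydrolyze, before cycloaddition occurs. The fallback keeps the benzannulation but uses a robust dienophile and attaches ring A afterwards by ketone synthesis. It sets out from 20. Heating 20 with methyl propiolate (toluene, 100 °C; then 1 M HCl, THF) should give, through the cis cycloadduct ester F1, methyl 4-hydroxy-3-[4-(2-{3-[(triisopropylsilyl)oxy]phenyl}ethyl)phenoxy]benzoate F2. O-Methylation (MeI, K2CO3, acetone) gives the methyl ether ester F3. Treatment with MeNHOMe·HCl and iPrMgCl (THF, −20 °C) gives the N-methoxy-N-methylamide F4. (2-Bromo-5-methoxybenzyl)magnesium bromide F5, made from purchased 2-bromo-5-methoxybenzyl bromide and Mg in Et2O at 0 °C, adds once to F4 to give the ring B methyl ether ketone F6. Ionic hydrogenation of F6 (Et3SiH, TFA) returns to the route at 24, and step 13 follows.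

2. Step 14 (Ullmann macrocyclization). Oxidative addition into the electron-rich, ortho-alkylated bromide may be slow, so that intermolecular coupling and hydrodebromination outrun ring closure. The fallback inverts the polarity at ring A and forms the same ether bond by Chan–Lam oxidative coupling at room temperature. It sets out from 25. Deprotonation and bromine–lithium exchange (n-BuLi, 2.2 equiv, THF, −78 °C), borylation with B(OiPr)3 and acidic work-up give the arylboronic acid F7. Cu(OAc)2, pyridine, 4 Å molecular sieves, CH2Cl2, air, rt, high dilution should then close the ring D–O–ring A bond and return to the route at 26.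

3. Step 8 (enol ether acylation). The acid chloride may be dehydrochlorinated to an aryloxyketene, which adds [2+2] to the vinyl ether, or the vinyl ether may polymerize under the acid released. The fallback builds the methoxy enone by conjugate addition instead. It sets out from 15. CDI then MeNHOMe·HCl gives the N-methoxy-N-methylamide F8. Ethynylmagnesium bromide (THF, 0 °C, acidic inverse quench) gives the aryloxymethyl ethynyl ketone F9. Base-catalyzed conjugate addition of methanol (MeOH, DABCO cat., 0 °C) should give the (E)-enone and return to the route at 19.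

**Further compounds**

F1 | step 10 | methyl cis-6-methoxy-3-[4-(2-{3-[(triisopropylsilyl)oxy]phenyl}ethyl)phenoxy]-4-[(trimethylsilyl)oxy]cyclohexa-1,4-diene-1-carboxylate (racemic, one enantiomer drawn) | CO[C@H]1C=C(O[Si](C)(C)C)[C@@H](Oc2ccc(CCc3cccc(O[Si](C(C)C)(C(C)C)C(C)C)c3)cc2)C=C1C(=O)OC
F2 | step 10 | methyl 4-hydroxy-3-[4-(2-{3-[(triisopropylsilyl)oxy]phenyl}ethyl)phenoxy]benzoate | COC(=O)c1ccc(O)c(Oc2ccc(CCc3cccc(O[Si](C(C)C)(C(C)C)C(C)C)c3)cc2)c1
F3 | step 10 | methyl 4-methoxy-3-[4-(2-{3-[(triisopropylsilyl)oxy]phenyl}ethyl)phenoxy]benzoate | COC(=O)c1ccc(OC)c(Oc2ccc(CCc3cccc(O[Si](C(C)C)(C(C)C)C(C)C)c3)cc2)c1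
F4 | step 10 | N,4-dimethoxy-N-methyl-3-[4-(2-{3-[(triisopropylsilyl)oxy]phenyl}ethyl)phenoxy]benzamide | CON(C)C(=O)c1ccc(OC)c(Oc2ccc(CCc3cccc(O[Si](C(C)C)(C(C)C)C(C)C)c3)cc2)c1
F5 | step 10 | (2-bromo-5-methoxybenzyl)magnesium bromide | COc1ccc(Br)c(C[Mg]Br)c1
F6 | step 10 | 2-(2-bromo-5-methoxyphenyl)-1-{4-methoxy-3-[4-(2-{3-[(triisopropylsilyl)oxy]phenyl}ethyl)phenoxy]phenyl}ethan-1-one | COc1ccc(Br)c(CC(=O)c2ccc(OC)c(Oc3ccc(CCc4cccc(O[Si](C(C)C)(C(C)C)C(C)C)c4)cc3)c2)c1
F7 | step 14 | {2-[2-(3-{4-[2-(3-hydroxyphenyl)ethyl]phenoxy}-4-methoxyphenyl)ethyl]-4-methoxyphenyl}boronic acid | COc1ccc(B(O)O)c(CCc2ccc(OC)c(Oc3ccc(CCc4cccc(O)c4)cc3)c2)c1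
F8 | step 8 | N-methoxy-N-methyl-2-[4-(2-{3-[(triisopropylsilyl)oxy]phenyl}ethyl)phenoxy]acetamide | CON(C)C(=O)COc1ccc(CCc2cccc(O[Si](C(C)C)(C(C)C)C(C)C)c2)cc1
F9 | step 8 | 1-[4-(2-{3-[(triisopropylsilyl)oxy]phenyl}ethyl)phenoxy]but-3-yn-2-one | C#CC(=O)COc1ccc(CCc2cccc(O[Si](C(C)C)(C(C)C)C(C)C)c2)cc1
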